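**Plan**

Ring letters: ring A is the 2,4-dihydroxyphenyl ring of the first ketone, ring B the central 4-hydroxyphenyl ring, ring C the resorcinol ring that carries ring B and the second ketone, ring D the terminal 4-hydroxyphenyl ring.
Retrosynthesis, in order: (a) the bond from the second ketone carbon to C-5 of ring C, giving pentaphenol 7 and acid 1; (b) the two O–CH3 bonds that mask ring C; (c) the ring B–ring C biaryl bond; (d) the bond from the first ketone carbon to ring A; (e) the C–Br bond on ring B.
Forward: no ring is built. The chain ring A–CO–CH2CH2–ring B–ring C–CO–CH2CH2–ring D is joined in the order ring B (bromination of 1), ring A (acylation of resorcinol), ring C (cross-coupling, then demethylation), ring D with its C3 acyl chain (final acylation). Acid 1 supplies both C6–C3 units.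
Enabling feature: in 7, ring C (numbered from the biaryl carbon C-1, hydroxyls on C-2 and C-4) is the only free resorcinol ring, and its C-5 is para to O-2 and ortho to O-4. Ring A is deactivated by its carbonyl and rings B and D carry one hydroxyl each, so the union needs no protecting group and gives the target directly.
Stereochemistry: the target is achiral, with no stereocentre and no stereogenic double bond, so none has to be set.

Key step: step 5

**Route**

Step 1
Reactants: 1 3-(4-hydroxyphenyl)propanoic acid
Product: 2 3-(3-bromo-4-hydroxyphenyl)propanoic acid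
Conditions: NBS (1.0 equiv), MeCN, 0 °C to rt
Reagents that add atoms: N-bromosuccinimide, O=C1CCC(=O)N1Br
Why: Electrophilic aromatic bromination of a para-substituted phenol; with the para position blocked by the side chain, one equivalent of NBS should brominate once ortho to the hydroxyl, the first bromine slowing a second substitution.

Step 2
Reactants: 2 3-(3-bromo-4-hydroxyphenyl)propanoic acid; 3 resorcinol (benzene-1,3-diol)
Product: 4 3-(3-bromo-4-hydroxyphenyl)-1-(2,4-dihydroxyphenyl)propan-1-one
Conditions: BF3·OEt2 (solvent and Lewis acid), 85 °C; then aq. NaOAc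
Reagents that add atoms: none
Why: Friedel–Crafts C-acylation of resorcinol by the free acid in BF3·OEt2 should take place para to one hydroxyl and ortho to the other, the ketone formed deactivates its ring against a second acylation, and the bromophenol ring of 2 is far less nucleophilic than resorcinol.

Step 3
Reactants: 4 3-(3-bromo-4-hydroxyphenyl)-1-(2,4-dihydroxyphenyl)propan-1-one; 5 (2,4-dimethoxyphenyl)boronic acid (1.5 equiv)
Product: 6 1-(2,4-dihydroxyphenyl)-3-[3-(2,4-dimethoxyphenyl)-4-hydroxyphenyl]propan-1-one
Conditions: Pd(OAc)2 (5 mol %), SPhos (10 mol %), K3PO4, dioxane/H2O (4:1), 90 °C; then aq. HCl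
Reagents that add atoms: none
Why: Suzuki–Miyaura cross-coupling; unprotected bromophenols couple as their phenoxides in aqueous base, the electron-rich bulky phosphine SPhos on zerovalent palladium should speed oxidative addition into the electron-rich C–Br bond, and the excess of 5 covers protodeboronation.

Step 4
Reactants: 6 1-(2,4-dihydroxyphenyl)-3-[3-(2,4-dimethoxyphenyl)-4-hydroxyphenyl]propan-1-one
Product: 7 1-(2,4-dihydroxyphenyl)-3-[3-(2,4-dihydroxyphenyl)-4-hydroxyphenyl]propan-1-one
Conditions: BBr3 (8 equiv), CH2Cl2, −78 °C to rt; then H2O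
Reagents that add atoms: none
Why: Lewis acid cleavage of aryl methyl ethers (BBr3 demethylation), in which bromide attacks the methyl carbon of each boron-bound ether; the aryl ketone and the saturated chain are inert to BBr3 at these temperatures and water releases the free phenols.

Step 5
Reactants: 7 1-(2,4-dihydroxyphenyl)-3-[3-(2,4-dihydroxyphenyl)-4-hydroxyphenyl]propan-1-one; 1 3-(4-hydroxyphenyl)propanoic acid (1.1 equiv)
Product: 8 1-(2,4-dihydroxyphenyl)-3-[3-[2,4-dihydroxy-5-[3-(4-hydroxyphenyl)propanoyl]phenyl]-4-hydroxyphenyl]propan-1-one (CID44566750)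
Conditions: BF3·OEt2 (solvent and Lewis acid), 80 °C; then aq. NaOAc
Reagents that add atoms: none
Why: BF3 binds the carboxyl group of 1 and makes its carbonyl carbon electrophilic enough for attack by C-5 of ring C, and loss of the ring proton and of water then gives the aryl ketone, which is the target itself. The closest known reaction type is the Friedel–Crafts C-acylation of unprotected resorcinols with free hydroxyphenyl-alkanoic acids in BF3·OEt2, the usual entry to 2,4-dihydroxyphenyl ketones such as dihydrochalcones and deoxybenzoins, as already used in step 2. No ring is closed and no stereocentre is formed. The step needs acylation on ring C only, at C-5 only and once only: ring C is the single free resorcinol of 7, its C-5 is para to the C-2 hydroxyl and ortho to the C-4 hydroxyl, C-3 between the two hydroxyls is hindered and C-6 is meta to both. Ring A is deactivated by its own Lewis-acid-bound carbonyl group, rings B and D are mono-phenols with blocked para positions, and the new ketone deactivates ring C against a second acylation.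

**Compound list**

1 | 3-(4-hydroxyphenyl)propanoic acid (phloretic acid) | OC(=O)CCc1ccc(O)cc1 | starting material
2 | 3-(3-bromo-4-hydroxyphenyl)propanoic acid | OC(=O)CCc1ccc(O)c(Br)c1 | intermediate
3 | resorcinol (benzene-1,3-diol) | Oc1cccc(O)c1 | starting material
4 | 3-(3-bromo-4-hydroxyphenyl)-1-(2,4-dihydroxyphenyl)propan-1-one | O=C(CCc1ccc(O)c(Br)c1)c1ccc(O)cc1O | intermediate
5 | (2,4-dimethoxyphenyl)boronic acid | COc1ccc(B(O)O)c(OC)c1 | starting material
6 | 1-(2,4-dihydroxyphenyl)-3-[3-(2,4-dimethoxyphenyl)-4-hydroxyphenyl]propan-1-one | O=C(CCc1ccc(O)c(-c2ccc(OC)cc2OC)c1)c1ccc(O)cc1O | intermediate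
7 | 1-(2,4-dihydroxyphenyl)-3-[3-(2,4-dihydroxyphenyl)-4-hydroxyphenyl]propan-1-one | O=C(CCc1ccc(O)c(-c2ccc(O)cc2O)c1)c1ccc(O)cc1O | intermediate
8 | 1-(2,4-dihydroxyphenyl)-3-[3-[2,4-dihydroxy-5-[3-(4-hydroxyphenyl)propanoyl]phenyl]-4-hydroxyphenyl]propan-1-one (CID44566750) | O=C(CCc1ccc(O)c(-c2cc(C(=O)CCc3ccc(O)cc3)c(O)cc2O)c1)c1ccc(O)cc1O | target

Total step count: 5. Longest linear sequence: 5 steps (1 → 2 → 4 → 6 → 7 → 8).

**Steps most likely to fail**

Step 5 (key step). The acylation may stray to ring A or to the phenolic oxygens, a second acyl group may enter, or the hot Lewis acid may dehydrate the 2,2'-dihydroxybiaryl unit of rings B and C towards a dibenzofuran. The fallback sets out from 7 and replaces the hot acid-mediated acylation by a Houben–Hoesch reaction at low temperature. Pentaphenol 7 and 3-(4-hydroxyphenyl)propanenitrile (commercial, N#CCCc1ccc(O)cc1) with ZnCl2 and dry HCl in Et2O at 0 °C should give the ring C ketiminium chloride of the target F1. The nitrilium electrophile attacks only resorcinol-type carbons, and the iminium salt cannot be acylated again. Hydrolysis of F1 in hot water comes back to the route at 8.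

Step 3. Oxidative addition into the electron-rich, phenoxide-bearing C–Br bond may be slow, the electron-rich boronic acid may protodeboronate, and the polyphenoxide may sequester palladium. The fallback sets out from 5 and makes the biaryl bond on a simple benzaldehyde, then builds the C3 chain by condensation instead of acylation. Coupling of 5 with 3-bromo-4-hydroxybenzaldehyde (commercial, O=Cc1ccc(O)c(Br)c1) under Pd(PPh3)4, Na2CO3, DME/H2O, 85 °C should give 4-hydroxy-3-(2,4-dimethoxyphenyl)benzaldehyde F2. Acid-catalysed Claisen–Schmidt condensation of F2 with 1-(2,4-dihydroxyphenyl)ethanone (commercial, CC(=O)c1ccc(O)cc1O), using HCl formed from SOCl2 in EtOH at rt, should give (E)-1-(2,4-dihydroxyphenyl)-3-[3-(2,4-dimethoxyphenyl)-4-hydroxyphenyl]prop-2-en-1-one F3. Hydrogenation of the enone double bond (H2, 1 atm, Pd/C, EtOAc, rt) comes back to the route at 6, and steps 1 and 2 are then not needed.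

Step 4. Cleavage of the methyl ether next to the biaryl axis may stay incomplete, boron may be retained by the polyphenol, or the strong Lewis acid may close the 2,2'-dioxygenated biaryl to a dibenzofuran. The fallback sets out from 4 and masks ring C with benzyl ethers that are removed by neutral hydrogenolysis. 4-Bromoresorcinol (commercial, Oc1ccc(Br)c(O)c1) with benzyl bromide (BrCc1ccccc1) and K2CO3 in DMF should give 2,4-bis(benzyloxy)-1-bromobenzene F4. Bromine–lithium exchange (n-BuLi, THF, −78 °C), B(OiPr)3 and aq. HCl should give [2,4-bis(benzyloxy)phenyl]boronic acid F5. Coupling of F5 with 4 under the conditions of step 3 should give 1-(2,4-dihydroxyphenyl)-3-[3-[2,4-bis(benzyloxy)phenyl]-4-hydroxyphenyl]propan-1-one F6. Hydrogenolysis of F6 (H2, 1 atm, Pd/C, EtOAc/MeOH, rt) comes back to the route at 7.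

**Further compounds**

F1 | step 5 | ring C ketiminium chloride of the target, 1-[5-[5-[3-(2,4-dihydroxyphenyl)-3-oxopropyl]-2-hydroxyphenyl]-2,4-dihydroxyphenyl]-3-(4-hydroxyphenyl)propan-1-iminium chloride | [Cl-].[NH2+]=C(CCc1ccc(O)cc1)c1cc(-c2cc(CCC(=O)c3ccc(O)cc3O)ccc2O)c(O)cc1O
F2 | step 3 | 4-hydroxy-3-(2,4-dimethoxyphenyl)benzaldehyde | O=Cc1ccc(O)c(-c2ccc(OC)cc2OC)c1
F3 | step 3 | (E)-1-(2,4-dihydroxyphenyl)-3-[3-(2,4-dimethoxyphenyl)-4-hydroxyphenyl]prop-2-en-1-one | O=C(/C=C/c1ccc(O)c(-c2ccc(OC)cc2OC)c1)c1ccc(O)cc1O
F4 | step 4 | 2,4-bis(benzyloxy)-1-bromobenzene | Brc1ccc(OCc2ccccc2)cc1OCc1ccccc1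
F5 | step 4 | [2,4-bis(benzyloxy)phenyl]boronic acid | OB(O)c1ccc(OCc2ccccc2)cc1OCc1ccccc1
F6 | step 4 | 1-(2,4-dihydroxyphenyl)-3-[3-[2,4-bis(benzyloxy)phenyl]-4-hydroxyphenyl]propan-1-one | O=C(CCc1ccc(O)c(-c2ccc(OCc3ccccc3)cc2OCc2ccccc2)c1)c1ccc(O)cc1O
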